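In a one-step world a chain grows at a steady pace until something stops it, so its length is pace times life; start from that.

    pre-initiator → initiator (k1 = 0.00720 s⁻¹)
    free monomer + living end → monomer in chains + living end, rate k2*[living end]*[free monomer] (k2 = 505 M⁻¹ s⁻¹)
    free monomer + initiator → living end + monomer in chains (k3 = 14.6 M⁻¹ s⁻¹)
    initiator + impurity → spent initiator (k4 = 69900 M⁻¹ s⁻¹)
    living end + transfer agent → dead chain (k5 = 13.8 M⁻¹ s⁻¹)

common to all: free monomer 0.010 M; transfer agent 3.00 mM; impurity 26 µM; time 2.0 min
- Saturday's: pre-initiator 0.20 mM
- Monday's: pre-initiator 0.050 mM

- which of the two ends with the longer chains by the average number of monomer units in a chain (chains begun, living or dead) ("neither" if they lie within 10%) (Saturday's / Monday's / neither)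
- average number of monomer units in a chain (chains begun, living or dead) at the end, Saturday's
- average number of monomer units in a chain (chains begun, living or dead) at the end, Monday's

Take the pace first: a living end adds free monomer at 505 M⁻¹ s⁻¹ times [free monomer], which is 5.05 s⁻¹ as charged. Now take the life. Even if the 116 µM of initiator released by the end in Saturday's flask each became a chain that died, hardly any of the transfer agent would go, so freeze [transfer agent] and treat the death of a living end as pseudo-first-order. The rate is 0.0414 s⁻¹, so an end lives 24.2 s on average.

Multiply pace by life to get the life length, the units a chain adds before it dies (the kinetic chain length): 122. Its formula holds no initiator, and it falls in step with [free monomer].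

Chains still living are young, though. Chains begun steadily through 2.0 min with [free monomer] frozen would average 97.6.

Next, count what starts chains, using the pre-initiator released by the end:

| Flask | Initiator released | Impurity charged | Difference |
|---|---|---|---|
| Saturday's | 116 µM | 26 µM | 89.7 µM |
| Monday's | 28.9 µM | 26 µM | 2.93 µM |

At the charges, initiator meets impurity at 1.82 s⁻¹ and free monomer at 0.146 s⁻¹, so the impurity takes it faster.

In Monday's flask the difference times the life length is about 3.57% of the free monomer, so freezing holds there. Its chains begin late, so I expect a little under 97.6. Saturday's flask has the larger difference, so expect its free monomer, and with it the life length, to sink. My reckoning stops at a direction there: shorter than Monday's, with no number.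

The forecast says Monday's, with 67 for Saturday's and 90 for Monday's, noting that “transfer limits each chain's growth time to about 24 s”.

The flask gives Monday's, with 88.7 against 68.2 for Saturday's. At 2.00 min, free monomer stands at 95.7% in Monday's flask and 45.0% in Saturday's. That puts Saturday's life length at 54.9 at the end, and its average lies between this and the 122 at the start. Reckon a neighbour of Saturday's with 7.5 × 10⁻⁴ M of transfer agent: its life length is 488 as charged and 105 with its 21.5% of free monomer at the end, and its average reads 104.

All constants were set for the occasion.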